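C5 of ring A (the thiophene carrying the ester arm) bears a single exocyclic CH2 held between that α-thienyl carbon and the senecioate oxygen. Cutting C5–CH2 and O–C(=O) together gives an α-thienyl anion, formaldehyde and 3-methylbut-2-enoyl chloride.
The isovalerate on the homopropargylic oxygen of the ring B side chain cannot meet n-BuLi, so this oxygen travels as its TBS ether and is exchanged for the ester in the last two steps.
The C5'(ring B)–C(sp) bond is cut by a Sonogashira disconnection to 5-bromo-2,2'-bithiophene and O-silylated but-3-yn-1-ol.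
No ring is formed at any stage: rings A and B and their C2–C2' bond are bought together in the bromobithiophene.

Key step: step 2

Remark: the target has no stereocentre and no configurable double bond (the senecioyl alkene carries two methyl groups on one carbon), so no stereocontrol is needed. Compound 2 is taken as a catalogue compound, otherwise one silylation away from but-3-yn-1-ol.

Step 1
Reactants: 1 5-bromo-2,2'-bithiophene; 2 tert-butyl(but-3-yn-1-yloxy)dimethylsilane
Product: 3 tert-butyl{[4-(2,2'-bithiophen-5-yl)but-3-yn-1-yl]oxy}dimethylsilane (alkyne on ring B; C5 of ring A still C–H)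
Conditions: PdCl2(PPh3)2 (3 mol %), CuI (5 mol %), Et3N, THF (degassed), 55 °C
Reagents that add atoms: none
Why: Sonogashira coupling, in which zerovalent palladium formed from PdCl2(PPh3)2 inserts into the thienyl C–Br bond, the copper acetylide of 2 transmetalates and reductive elimination forms the C(sp2)–C(sp) bond, while the silyl ether is inert to the amine medium.

Step 2
Reactants: 3 tert-butyl{[4-(2,2'-bithiophen-5-yl)but-3-yn-1-yl]oxy}dimethylsilane; 4 formaldehyde (monomer); 5 3-methylbut-2-enoyl chloride
Product: 8 [5'-(4-{[tert-butyl(dimethyl)silyl]oxy}but-1-yn-1-yl)-2,2'-bithiophen-5-yl]methyl 3-methylbut-2-enoate, via thienyllithium 6 (not isolated), via lithium alkoxide 7 (not isolated)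
Conditions: n-BuLi (0.95 equiv), THF, −78 °C, 1 h; 4 (1.05 equiv per Li, assayed cold THF solution of the monomer from cracked dry paraformaldehyde), −78 → −20 °C; 5 (1.2 equiv), −78 → 0 °C; aq. NaHCO3
Reagents that add atoms: formaldehyde 4, C=O; 3-methylbut-2-enoyl chloride 5, CC(C)=CC(=O)Cl
Why: n-BuLi removes the C5–H of ring A, whose carbanion lies in an sp2 orbital next to sulfur, to give thienyllithium 6, which adds to the carbonyl carbon of monomeric formaldehyde (C5–CH2 bond) and leaves the primary lithium alkoxide 7. Alkoxide 7 then attacks 5 by addition–elimination at the acyl carbon (O–acyl bond) with loss of LiCl, so the acid-sensitive bithienylmethanol is never handled. The closest known reaction type is the α-lithiation and hydroxymethylation of thiophenes, joined to the one-pot acyl chloride quench of the alkoxide from an organolithium–aldehyde addition. No ring closes and no stereocentre arises. Site selectivity is needed against the β-C–H bonds and the propargylic CH2, and it is secured because C5–H is the only α-C–H left in 3 and is kinetically far more acidic at −78 °C, with a slight deficit of base leaving no n-BuLi to attack elsewhere. The flask holds no amine, so 5 cannot be dehydrochlorinated to the vinylketene that would deliver the deconjugated 3-methylbut-3-enoate, and formaldehyde is dosed close to one equivalent so that hemiformal alkoxides are not acylated.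

Step 3
Reactants: 8 [5'-(4-{[tert-butyl(dimethyl)silyl]oxy}but-1-yn-1-yl)-2,2'-bithiophen-5-yl]methyl 3-methylbut-2-enoate
Product: 9 [5'-(4-hydroxybut-1-yn-1-yl)-2,2'-bithiophen-5-yl]methyl 3-methylbut-2-enoate
Conditions: TBAF (1.3 equiv), AcOH (1.3 equiv), THF, 0 °C → rt
Reagents that add atoms: none
Why: Fluoride-mediated desilylation driven by the strong Si–F bond, in which acetic acid protonates the released alkoxide at once and keeps the medium near neutral, so the senecioate should not be transesterified and the ionisable bithienylmethyl C–O bond should not be solvolysed.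

Step 4
Reactants: 9 [5'-(4-hydroxybut-1-yn-1-yl)-2,2'-bithiophen-5-yl]methyl 3-methylbut-2-enoate; 10 3-methylbutanoyl chloride
Product: 11 [5'-(4-{[3-methylbutanoyl]oxy}but-1-yn-1-yl)-2,2'-bithiophen-5-yl]methyl 3-methylbut-2-enoate (target CNP0114739.0)
Conditions: pyridine (2 equiv), DMAP (5 mol %), CH2Cl2, 0 °C → rt
Reagents that add atoms: 3-methylbutanoyl chloride 10, CC(C)CC(=O)Cl
Why: DMAP-catalysed O-acylation of an unhindered primary alcohol through the acylpyridinium ion, with pyridine taking up HCl so that the acid-labile thienylmethyl ester, the conjugated ester, the alkyne and the bithiophene stay untouched.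

Compound list
1 | 5-bromo-2,2'-bithiophene | Brc1ccc(-c2cccs2)s1 | starting material
2 | tert-butyl(but-3-yn-1-yloxy)dimethylsilane | C#CCCO[Si](C)(C)C(C)(C)C | starting material
3 | tert-butyl{[4-(2,2'-bithiophen-5-yl)but-3-yn-1-yl]oxy}dimethylsilane | CC(C)(C)[Si](C)(C)OCCC#Cc1ccc(-c2cccs2)s1 | intermediate
4 | formaldehyde (monomer, cracked from commercial paraformaldehyde) | C=O | starting material
5 | 3-methylbut-2-enoyl chloride (senecioyl chloride) | CC(C)=CC(=O)Cl | starting material
6 | [5'-(4-{[tert-butyl(dimethyl)silyl]oxy}but-1-yn-1-yl)-2,2'-bithiophen-5-yl]lithium (not isolated) | [Li]c1ccc(-c2ccc(C#CCCO[Si](C)(C)C(C)(C)C)s2)s1 | intermediate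
7 | lithium [5'-(4-{[tert-butyl(dimethyl)silyl]oxy}but-1-yn-1-yl)-2,2'-bithiophen-5-yl]methoxide (not isolated) | [Li]OCc1ccc(-c2ccc(C#CCCO[Si](C)(C)C(C)(C)C)s2)s1 | intermediate
8 | [5'-(4-{[tert-butyl(dimethyl)silyl]oxy}but-1-yn-1-yl)-2,2'-bithiophen-5-yl]methyl 3-methylbut-2-enoate | CC(C)=CC(=O)OCc1ccc(-c2ccc(C#CCCO[Si](C)(C)C(C)(C)C)s2)s1 | intermediate
9 | [5'-(4-hydroxybut-1-yn-1-yl)-2,2'-bithiophen-5-yl]methyl 3-methylbut-2-enoate | CC(C)=CC(=O)OCc1ccc(-c2ccc(C#CCCO)s2)s1 | intermediate
10 | 3-methylbutanoyl chloride (isovaleryl chloride) | CC(C)CC(=O)Cl | starting material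
11 | [5'-(4-{[3-methylbutanoyl]oxy}but-1-yn-1-yl)-2,2'-bithiophen-5-yl]methyl 3-methylbut-2-enoate | CC(C)=CC(=O)OCc1ccc(-c2ccc(C#CCCOC(=O)CC(C)C)s2)s1 | target

Total step count: 4
Longest linear sequence: 4 steps (1 → 3 → 8 → 9 → 11)

Steps most likely to fail

Step 2. Three processes could erode the step.
- Deprotonation at the propargylic CH2 could compete, followed by β-elimination of the silyloxy group.
- The alkoxide could take up further formaldehyde before it is acylated.
- Residual organolithium could attack the acyl chloride.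

The fallback sets out from 1 and brings in the exocyclic carbon by electrophilic substitution, before the alkyne is present. Vilsmeier–Haack formylation of 1 (POCl3, DMF, 1,2-dichloroethane, 60 °C, then aq. NaOAc) at the free α-position should give 5'-bromo-2,2'-bithiophene-5-carbaldehyde F1. Sonogashira coupling of F1 with 2 (PdCl2(PPh3)2, CuI, Et3N, THF) should give 5'-(4-{[tert-butyl(dimethyl)silyl]oxy}but-1-yn-1-yl)-2,2'-bithiophene-5-carbaldehyde F2. Reduction with NaBH4 (MeOH/THF, 0 °C) should give [5'-(4-{[tert-butyl(dimethyl)silyl]oxy}but-1-yn-1-yl)-2,2'-bithiophen-5-yl]methanol F3. One equivalent of n-BuLi at −78 °C removes only the O–H proton of F3, so the fallback comes back to the route at 7. Compound 7 is then acylated with 5, free of amine, to 8.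

Step 3. Fluoride or the transient alkoxide could cleave or transfer the senecioyl group, or the bithienylmethyl C–O bond could ionise during unmasking. The fallback sets out from 10, drops the silyl group altogether and attaches the finished side chain last.
- Compound 10 acylates commercial but-3-yn-1-ol (C#CCCO; pyridine, CH2Cl2, 0 °C) to give but-3-yn-1-yl 3-methylbutanoate F4.
- Commercial 5,5'-dibromo-2,2'-bithiophene (Brc1ccc(-c2ccc(Br)s2)s1) undergoes a single bromine–lithium exchange (n-BuLi, 1.0 equiv, THF, −78 °C) to (5'-bromo-2,2'-bithiophen-5-yl)lithium F5.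
- F5 takes up 4 to give lithium (5'-bromo-2,2'-bithiophen-5-yl)methoxide F6, which is acylated in the same flask with 5 to (5'-bromo-2,2'-bithiophen-5-yl)methyl 3-methylbut-2-enoate F7.
- Sonogashira coupling of F7 with F4 (PdCl2(PPh3)2, CuI, Et3N, THF, 50 °C) comes back to the route at 11.

Step 1. Oxidative addition into the electron-rich thienyl C–Br bond could be slow, which would let oxidative Glaser-type dimerisation consume the alkyne. The fallback sets out from 2 and forms the inter-ring bond last. Compound 2 is coupled at room temperature with commercial 2-bromo-5-iodothiophene (Brc1ccc(I)s1; PdCl2(PPh3)2, CuI, Et3N), where only the C–I bond should react, to give tert-butyl{[4-(5-bromothiophen-2-yl)but-3-yn-1-yl]oxy}dimethylsilane F8. Suzuki–Miyaura coupling of F8 with thiophen-2-ylboronic acid (OB(O)c1cccs1; Pd(PPh3)4, K2CO3, DME/H2O, 80 °C) attaches ring A and comes back to the route at 3.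

Further compounds
F1 | step 2 | 5'-bromo-2,2'-bithiophene-5-carbaldehyde | O=Cc1ccc(-c2ccc(Br)s2)s1
F2 | step 2 | 5'-(4-{[tert-butyl(dimethyl)silyl]oxy}but-1-yn-1-yl)-2,2'-bithiophene-5-carbaldehyde | O=Cc1ccc(-c2ccc(C#CCCO[Si](C)(C)C(C)(C)C)s2)s1
F3 | step 2 | [5'-(4-{[tert-butyl(dimethyl)silyl]oxy}but-1-yn-1-yl)-2,2'-bithiophen-5-yl]methanol | OCc1ccc(-c2ccc(C#CCCO[Si](C)(C)C(C)(C)C)s2)s1
F4 | step 3 | but-3-yn-1-yl 3-methylbutanoate | C#CCCOC(=O)CC(C)C
F5 | step 3 | (5'-bromo-2,2'-bithiophen-5-yl)lithium | [Li]c1ccc(-c2ccc(Br)s2)s1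
F6 | step 3 | lithium (5'-bromo-2,2'-bithiophen-5-yl)methoxide | [Li]OCc1ccc(-c2ccc(Br)s2)s1
F7 | step 3 | (5'-bromo-2,2'-bithiophen-5-yl)methyl 3-methylbut-2-enoate | CC(C)=CC(=O)OCc1ccc(-c2ccc(Br)s2)s1
F8 | step 1 | tert-butyl{[4-(5-bromothiophen-2-yl)but-3-yn-1-yl]oxy}dimethylsilane | CC(C)(C)[Si](C)(C)OCCC#Cc1ccc(Br)s1
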